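Locants used throughout: the flavan-3,4-diol unit is rings A/C/B with atoms O1 to C8a; the 4-aryl flavan-3-ol unit is rings D/F/E with primed atoms; the two are joined C4'–C6. Compound numbers are those of the list after the steps. Bn = benzyl, TBS = tert-butyldimethylsilyl. FL = the (2R,3R)-3,7,8-tris(benzyloxy)-2-[3,4-bis(benzyloxy)phenyl]chroman-4-yl group (2,3-cis), bonded through C4 with the 4-aryl bond trans to O3. Its C4 descriptor is R while O7 of ring A is benzylated and S while it is a free hydroxyl; this is a change of CIP priority, not of configuration.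

Analysis of the target

The target 31 is a biflavonoid. A flavan-3,4-diol (ring A 7,8-dihydroxylated, ring B a 4-hydroxyphenyl group) carries at C6 a 4-aryl flavan-3-ol (ring D 7',8'-dihydroxylated, ring E a catechol). There are six stereocentres: C2, C3 and C4 are all-cis (2R,3R,4R), and C2', C3' and C4' are 2',3'-cis-3',4'-trans (2'R,3'R,4'S). The two clusters are held apart by ring A and cannot control each other, but both contain the same (2R,3R)-cis aryl/oxygen pair. The C4 hydroxyl is benzylic and para to O7, so acid ionises it to a quinone methide. O1–C2 and O1'–C2' are benzylic ethers of electron-rich aryl groups, the C4'–C6 bond is acid-labile like any interflavan bond, and the seven phenolic hydroxyls on four oxygen-rich rings oxidise readily in base and air. The main difficulty is the cis,cis triad at C2 to C4: any ring C closure that makes or breaks a bond at C2 or C4 passes through a benzylic cation and erodes it. A second difficulty is the substitution of ring A, which must be linked at C6 and not at C5. The strategy rests on the fact that O1 joins the sp3 carbon C2 to the aromatic carbon C8a, so ring C can be closed at the aryl–oxygen bond O1–C8a, away from every stereocentre. In addition, rings A and D share the same pattern (oxygen at C7 and C8, heteroatom at C8a, carbon at C4a), so one bromo aldehyde can supply both.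

Retrosynthetic reasoning

31 back to 29. All seven phenols and the secondary oxygens O3 and O3' are carried as benzyl ethers and O4 as a silyl ether. The silyl group is taken off first, on the fully benzylated 29 (giving 30), and the nine benzyl ethers are removed by hydrogenolysis in the last step. The air- and acid-sensitive decaol 31 then only needs filtering and evaporating.

29 back to 28. Ring C is cut at O1–C8a. Cutting O1–C2 would require a substitution at benzylic C2, and cutting C4–C4a a Friedel–Crafts reaction at C4; both put a cation next to the triad. With the cut at O1–C8a the triad is assembled in an open chain, and the forward step only has to arylate the free C2 hydroxyl of 28 with the neighbouring C8a bromide under copper catalysis. O3 (benzyl) and O4 (silyl) are blocked, and the 2,3-syn-3,4-anti chain becomes the 2,3-cis-3,4-cis ring.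

28 back to 25 and 27. The C2–ring B bond is cut next. The forward reaction is the addition of aryl Grignard reagent 27 (from bromide 26) to the α-benzyloxy aldehyde 25 under chelation control. This gives the 2,3-syn alcohol with the C2 hydroxyl free, which is exactly what the ring closure needs. The silyl ether at O4 is chosen because it does not chelate.

25 back to 20 and 3. The C3–C4 bond is cut, with the formyl carbon of 25 traced to a vinyl group. Forward, the (E)-γ-benzyloxyallylboronate 3 adds to aldehyde 20 under a chiral Brønsted acid. The E geometry gives the 3,4-anti pair and the catalyst sets the absolute configuration (22). Silylation (23) and oxidative cleavage of the alkene then give 25.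

20 back to 16 and 17. The interflavan bond C4'–C6 is cut. Forward, the benzylic 4-hydroxyl of 16 is ionised by a Lewis acid and the cation is captured by ring A. A 2,3-cis flavan-4-yl cation is attacked anti to its 3-substituent, which gives the required 3',4'-trans bond. Ring A is used as catechol 17: the free C7 hydroxyl directs attack to C6, the formyl group is masked as a dithiane so that it neither deactivates the ring nor suffers under acid, and the bromine is already in place at C8a. Benzylation of 18 (giving 19) and unmasking then give 20.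

16 back to 6, 3 and 13. The lower unit has the same ring pattern and the same (2R,3R)-cis pair as the upper unit, so it is made by the same operations. These are alkoxyallylboration of 6 with 3 (8), silylation (9), alkene cleavage (11), chelation-controlled addition of 13 (from 12) to give 14, and copper-catalysed closure of ring F (15). Its C4' oxygen, set free in 16, then serves as the leaving group. The closure of ring F is the same reaction as the key step on a simpler substrate and rehearses it.

6, 17 and 3 back to 4 and 1. Both 6 and 17 come from catechol aldehyde 5, which is made by demethylation of 2-bromoisovanillin 4; this fixes the bromine position from the start. Reagent 3 comes from benzyl propargyl ether 1 by hydroboration (2) and double-bond transposition.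

Alternatives that were turned down

Alternative 1: Both pyran rings are cut at the benzylic bonds O1–C2 and O1'–C2'. In the forward step the bis(cis-epoxide) A2, with free phenols at C8a and C8a', is treated with mild acid. Each phenol opens its epoxide at the benzylic carbon in a 6-endo manner with inversion, giving A1. In its favour, two rings close in one operation and O3 and O3' emerge free, so the route is shorter than the chosen one. Against it, C2 and C2' carry 4-benzyloxyphenyl and 3,4-bis(benzyloxy)phenyl groups. Such epoxides ionise under acid before the phenol arrives, so inversion is not secured and the more stable 2,3-trans isomers can form at two centres at once. 5-exo attack at C3 and C3' also competes. The two cis-epoxides would have to be set by catalyst control on Z-alkenes in a molecule that already carries C4 and C4', and aryl-conjugated Z-alkenes tend to give some trans-epoxide. Alternative 1 is stronger on step economy. The chosen strategy offers stereochemical security instead, because C2 never carries a leaving group.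

Alternative 2: Only ring F is cut, at O1'–C2', and C4' is created by differentiating two identical aryl groups. In the forward step epoxide A4, whose C4' carries two 2-hydroxy-3,4-bis(benzyloxy)phenyl groups, is opened at C2' by one of the two phenols to give A3; the other aryl group becomes ring A. In its favour, both C4'–aryl bonds are made on a symmetrical stage with no regiochemical question at ring A, and one step sets C4' and closes ring F. Against it, the same ionisation at C2' threatens the 2',3'-cis relationship, and the choice between the two diastereotopic phenols, which decides 3',4'-trans against cis, rests only on a conformational preference. A3 also answers only the lower half. Its ring A has oxygen at C8a and no carbon at C4a, so ring C would still have to be built, most naturally from the C8a oxygen onto benzylic C2, which brings back the problem the chosen disconnection avoids. Alternative 2 is stronger on the regiochemistry of ring A. The chosen strategy gives a complete answer for ring C and a C4' configuration that follows from the known facial preference of a cyclic cation.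

Alternative 3: Ring F and the interflavan bond are cut at C4'–C4a' and C4'–C6. In the forward step a boron Lewis acid makes the α-benzyloxy β-aryloxy aldehyde A6 cyclise onto ring D. The resulting 4'-carbinol ionises and is captured by C6 of the finished upper unit A7, giving A5. In its favour, it is the most convergent plan: two carbon–carbon bonds and one ring form in a single late operation, and the longest linear sequence would be the shortest of all. Against it, A7 already contains the all-cis triad, and its C4–O bond, para to the free O7, is the bond most easily ionised by the same Lewis acid, so epimerisation at C4 and self-condensation compete with the capture. In A6 the benzylic aryl ether at C2' and the α-stereocentre are exposed to the acid as well. Alternative 3 is stronger on convergence. The chosen strategy builds the acid-labile triad only after the last acidic step and closes ring C under basic conditions.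

Key step: step 19

Assumption: (S)-TRIP is taken to direct allyl transfer from a pinacol allylboronate to the Si face of an aryl aldehyde; if the sense of induction proved opposite, the mirror-image acid would be used in steps 5 and 15.

Step 1
Reactants: 1 benzyl propargyl ether [3-(benzyloxy)prop-1-yne]
Product: 2 2-[(E)-3-(benzyloxy)prop-1-en-1-yl]-4,4,5,5-tetramethyl-1,3,2-dioxaborolane
Conditions: pinacolborane (1.2 equiv), Cp2Zr(H)Cl (5 mol%), Et3N (10 mol%), neat, 60 °C
Reagents that add atoms: pinacolborane, B1OC(C)(C)C(C)(C)O1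
Why: Zirconocene hydride-catalysed hydroboration of a terminal alkyne; syn addition with boron at the terminal carbon should give only the (E)-alkenylboronate.

Step 2
Reactants: 2 2-[(E)-3-(benzyloxy)prop-1-en-1-yl]-4,4,5,5-tetramethyl-1,3,2-dioxaborolane
Product: 3 2-[(E)-3-(benzyloxy)prop-2-en-1-yl]-4,4,5,5-tetramethyl-1,3,2-dioxaborolane
Conditions: [Ir(cod)(PPh2Me)2]PF6 (3 mol%, activated with H2, then degassed), THF, rt
Reagents that add atoms: none
Why: Iridium hydride-catalysed 1,3-hydrogen shift, the isomerisation known for allyl ethers and for 3-silyloxy-1-propenylboronates; the double bond moves into conjugation with oxygen as the trans enol ether, which turns the alkenylboronate into the (E)-γ-alkoxyallylboronate.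

Step 3
Reactants: 4 2-bromoisovanillin (2-bromo-3-hydroxy-4-methoxybenzaldehyde)
Product: 5 2-bromo-3,4-dihydroxybenzaldehyde
Conditions: BBr3 (2.5 equiv), CH2Cl2, −78 °C to rt; H2O
Reagents that add atoms: none
Why: Lewis acid cleavage of the aryl methyl ether; the formyl group and the aryl bromide are inert to BBr3 under these conditions.

Step 4
Reactants: 5 2-bromo-3,4-dihydroxybenzaldehyde
Product: 6 3,4-bis(benzyloxy)-2-bromobenzaldehyde
Conditions: BnBr (2.4 equiv), K2CO3, DMF, 60 °C
Reagents that add atoms: benzyl bromide, BrCc1ccccc1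
Why: Williamson ether synthesis on both phenols.

Step 5
Reactants: 6 3,4-bis(benzyloxy)-2-bromobenzaldehyde; 3 2-[(E)-3-(benzyloxy)prop-2-en-1-yl]-4,4,5,5-tetramethyl-1,3,2-dioxaborolane
Product: 8 (1R,2S)-2-(benzyloxy)-1-[3,4-bis(benzyloxy)-2-bromophenyl]but-3-en-1-ol, via pinacol borate ester 7 (not isolated)
Conditions: 3 (1.3 equiv), (S)-TRIP [(S)-3,3'-bis(2,4,6-triisopropylphenyl)-1,1'-binaphthyl-2,2'-diyl hydrogen phosphate] (5 mol%), 4 Å MS, toluene, −30 °C; aq. NaHCO3
Reagents that add atoms: none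
Why: Chiral phosphoric acid-catalysed allylboration through a closed six-membered chair transition state; the E geometry of 3 places OBn equatorial and gives the 1,2-anti pair, and the acid directs the allyl carbon to the Si face of 6, so the benzyloxy carbon (future C3') and the carbinol carbon (future C4') should form as the (1R,2S) isomer. Borate 7 is hydrolysed on work-up.

Step 6
Reactants: 8 (1R,2S)-2-(benzyloxy)-1-[3,4-bis(benzyloxy)-2-bromophenyl]but-3-en-1-ol
Product: 9 (1R,2S)-2-(benzyloxy)-1-[3,4-bis(benzyloxy)-2-bromophenyl]-1-[(tert-butyldimethylsilyl)oxy]but-3-ene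
Conditions: TBSOTf (1.3 equiv), 2,6-lutidine, CH2Cl2, 0 °C
Reagents that add atoms: tert-butyldimethylsilyl trifluoromethanesulfonate, CC(C)(C)[Si](C)(C)OS(=O)(=O)C(F)(F)F
Why: Silylation of the hindered benzylic alcohol with a silyl triflate; the silyl ether does not chelate magnesium in step 8 and withstands carbonate at 110 °C in step 9.

Step 7
Reactants: 9 (1R,2S)-2-(benzyloxy)-1-[3,4-bis(benzyloxy)-2-bromophenyl]-1-[(tert-butyldimethylsilyl)oxy]but-3-ene
Product: 11 (2R,3R)-2-(benzyloxy)-3-[3,4-bis(benzyloxy)-2-bromophenyl]-3-[(tert-butyldimethylsilyl)oxy]propanal, via 1,2-diol 10 (not isolated)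
Conditions: OsO4 (2 mol%), NaIO4 (4 equiv), 2,6-lutidine (2 equiv), 1,4-dioxane–H2O 3:1, rt
Reagents that add atoms: osmium tetroxide, O=[Os](=O)(=O)=O (delivers the oxygen; turned over by sodium periodate, [Na+].[O-]I(=O)(=O)=O)
Why: Lemieux–Johnson oxidation: OsO4 dihydroxylates the only alkene to diol 10 and periodate cleaves it; 2,6-lutidine buffers the mixture so that the α-benzyloxy aldehyde is not epimerised. Crude 11 is used at once.

Step 8
Reactants: 11 (2R,3R)-2-(benzyloxy)-3-[3,4-bis(benzyloxy)-2-bromophenyl]-3-[(tert-butyldimethylsilyl)oxy]propanal; 12 1,2-bis(benzyloxy)-4-bromobenzene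
Product: 14 (1R,2S,3R)-2-(benzyloxy)-1-[3,4-bis(benzyloxy)phenyl]-3-[3,4-bis(benzyloxy)-2-bromophenyl]-3-[(tert-butyldimethylsilyl)oxy]propan-1-ol, via 3,4-bis(benzyloxy)phenylmagnesium bromide 13 (not isolated)
Conditions: 12, Mg, THF, rt; then added to 11, MgBr2·OEt2, CH2Cl2, −78 °C; aq. NH4Cl
Reagents that add atoms: none
Why: Cram-chelate addition: magnesium bridges the formyl oxygen and the α-benzyloxy oxygen (the β-silyloxy group does not compete), and Grignard reagent 13 attacks the chelate from the face of the α-hydrogen, which should give the 1,2-syn alcohol (future C2', R).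

Step 9
Reactants: 14 (1R,2S,3R)-2-(benzyloxy)-1-[3,4-bis(benzyloxy)phenyl]-3-[3,4-bis(benzyloxy)-2-bromophenyl]-3-[(tert-butyldimethylsilyl)oxy]propan-1-ol
Product: 15 (2R,3S,4R)-3,7,8-tris(benzyloxy)-2-[3,4-bis(benzyloxy)phenyl]-4-[(tert-butyldimethylsilyl)oxy]chromane (2,3-cis-3,4-cis)
Conditions: CuI (10 mol%), 3,4,7,8-tetramethyl-1,10-phenanthroline (20 mol%), Cs2CO3 (2 equiv), toluene, 110 °C, argon
Reagents that add atoms: none
Why: Ullmann-type intramolecular O-arylation of a secondary alkoxide by an aryl bromide (6-exo closure of ring F at the sp2 carbon C8a'); no bond to a stereocentre is broken, so the syn,anti chain becomes the 2,3-cis-3,4-cis flavan. This is the reaction of step 19 on a simpler substrate and rehearses it.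

Step 10
Reactants: 15 (2R,3S,4R)-3,7,8-tris(benzyloxy)-2-[3,4-bis(benzyloxy)phenyl]-4-[(tert-butyldimethylsilyl)oxy]chromane
Product: 16 (2R,3R,4R)-3,7,8-tris(benzyloxy)-2-[3,4-bis(benzyloxy)phenyl]chroman-4-ol
Conditions: Bu4NF, AcOH (1:1), THF, 0 °C to rt
Reagents that add atoms: none
Why: Fluoride cleavage of the silyl ether, buffered with acetic acid; the free 4-hydroxyl is the leaving group of step 12.

Step 11
Reactants: 5 2-bromo-3,4-dihydroxybenzaldehyde
Product: 17 3-bromo-4-(1,3-dithian-2-yl)benzene-1,2-diol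
Conditions: propane-1,3-dithiol (1.1 equiv), BF3·OEt2 (0.2 equiv), CH2Cl2–THF, 0 °C to rt
Reagents that add atoms: propane-1,3-dithiol, SCCCS
Why: Lewis acid-catalysed dithioacetalisation; the dithiane masks the formyl group, removes its deactivating effect on ring A and withstands the acid of step 12.

Step 12
Reactants: 16 (2R,3R,4R)-3,7,8-tris(benzyloxy)-2-[3,4-bis(benzyloxy)phenyl]chroman-4-ol; 17 3-bromo-4-(1,3-dithian-2-yl)benzene-1,2-diol
Product: 18 3-bromo-4-(1,3-dithian-2-yl)-6-[(4S)-FL]benzene-1,2-diol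
Conditions: 17 (3 equiv), BF3·OEt2 (0.2 equiv), 4 Å MS, CH2Cl2–1,4-dioxane 4:1, −20 to 0 °C
Reagents that add atoms: none
Why: Acid-catalysed Friedel–Crafts alkylation, the flavan-3,4-diol/phenol condensation of proanthocyanidin chemistry: ionisation of the C4' hydroxyl gives a cation stabilised by O7' and O1', which the excess catechol 17 should capture through C6, ortho to the C7 hydroxyl and para to bromine, while C5 is shielded by the dithianyl group. The nucleophile enters anti to the pseudo-axial 3'-benzyloxy group of the 2',3'-cis cation, so C4' should form 3',4'-trans.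

Step 13
Reactants: 18 3-bromo-4-(1,3-dithian-2-yl)-6-[(4S)-FL]benzene-1,2-diol
Product: 19 2-{3,4-bis(benzyloxy)-2-bromo-5-[(4R)-FL]phenyl}-1,3-dithiane
Conditions: BnBr (3 equiv), K2CO3, DMF, 50 °C
Reagents that add atoms: benzyl bromide, BrCc1ccccc1
Why: Williamson ether synthesis on the two phenols of ring A; the phenoxides are far more nucleophilic than the thioacetal sulfur.

Step 14
Reactants: 19 2-{3,4-bis(benzyloxy)-2-bromo-5-[(4R)-FL]phenyl}-1,3-dithiane
Product: 20 3,4-bis(benzyloxy)-2-bromo-5-[(4R)-FL]benzaldehyde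
Conditions: MeI (excess), CaCO3, MeCN–H2O 9:1, 45 °C
Reagents that add atoms: water, O
Why: Alkylative hydrolysis of the dithiane (S-methylation to a sulfonium ion, then hydrolysis) under neutral conditions that spare the aryl bromide, the benzyl ethers and the interflavan bond.

Step 15
Reactants: 20 3,4-bis(benzyloxy)-2-bromo-5-[(4R)-FL]benzaldehyde; 3 2-[(E)-3-(benzyloxy)prop-2-en-1-yl]-4,4,5,5-tetramethyl-1,3,2-dioxaborolane
Product: 22 (1R,2S)-2-(benzyloxy)-1-{3,4-bis(benzyloxy)-2-bromo-5-[(4R)-FL]phenyl}but-3-en-1-ol, via pinacol borate ester 21 (not isolated)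
Conditions: 3 (1.5 equiv), (S)-TRIP [(S)-3,3'-bis(2,4,6-triisopropylphenyl)-1,1'-binaphthyl-2,2'-diyl hydrogen phosphate] (10 mol%), 4 Å MS, toluene, −30 °C; aq. NaHCO3
Reagents that add atoms: none
Why: The same chiral phosphoric acid-catalysed allylboration as in step 5: the chair transition state with the E reagent gives the 3,4-anti pair, and Si-face attack sets C4 as R and the benzyloxy carbon C3 with it. The remote lower unit should not affect the catalyst-controlled face selection.

Step 16
Reactants: 22 (1R,2S)-2-(benzyloxy)-1-{3,4-bis(benzyloxy)-2-bromo-5-[(4R)-FL]phenyl}but-3-en-1-ol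
Product: 23 (1R,2S)-2-(benzyloxy)-1-{3,4-bis(benzyloxy)-2-bromo-5-[(4R)-FL]phenyl}-1-[(tert-butyldimethylsilyl)oxy]but-3-ene
Conditions: TBSOTf (1.5 equiv), 2,6-lutidine, CH2Cl2, 0 °C
Reagents that add atoms: tert-butyldimethylsilyl trifluoromethanesulfonate, CC(C)(C)[Si](C)(C)OS(=O)(=O)C(F)(F)F
Why: Silylation of the benzylic alcohol with a silyl triflate buffered by 2,6-lutidine, as in step 6.

Step 17
Reactants: 23 (1R,2S)-2-(benzyloxy)-1-{3,4-bis(benzyloxy)-2-bromo-5-[(4R)-FL]phenyl}-1-[(tert-butyldimethylsilyl)oxy]but-3-ene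
Product: 25 (2R,3R)-2-(benzyloxy)-3-{3,4-bis(benzyloxy)-2-bromo-5-[(4R)-FL]phenyl}-3-[(tert-butyldimethylsilyl)oxy]propanal, via 1,2-diol 24 (not isolated)
Conditions: OsO4 (3 mol%), NaIO4 (4 equiv), 2,6-lutidine (2 equiv), 1,4-dioxane–H2O 3:1, rt
Reagents that add atoms: osmium tetroxide, O=[Os](=O)(=O)=O (delivers the oxygen; turned over by sodium periodate, [Na+].[O-]I(=O)(=O)=O)
Why: Lemieux–Johnson oxidation of the only alkene, as in step 7; the benzyl ethers and the electron-rich rings are not attacked by OsO4, and the buffered medium protects the α-stereocentre.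

Step 18
Reactants: 25 (2R,3R)-2-(benzyloxy)-3-{3,4-bis(benzyloxy)-2-bromo-5-[(4R)-FL]phenyl}-3-[(tert-butyldimethylsilyl)oxy]propanal; 26 1-(benzyloxy)-4-bromobenzene
Product: 28 (1R,2S,3R)-2-(benzyloxy)-1-[4-(benzyloxy)phenyl]-3-{3,4-bis(benzyloxy)-2-bromo-5-[(4R)-FL]phenyl}-3-[(tert-butyldimethylsilyl)oxy]propan-1-ol, via 4-(benzyloxy)phenylmagnesium bromide 27 (not isolated)
Conditions: 26, Mg, THF, rt; then added to 25, MgBr2·OEt2, CH2Cl2, −78 °C; aq. NH4Cl
Reagents that add atoms: none
Why: Cram-chelate addition as in step 8: magnesium bridges the formyl and α-benzyloxy oxygens, and Grignard reagent 27 attacks from the face of the α-hydrogen, which should set C2 as R (2,3-syn) and leave its hydroxyl free for the ring closure.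

Step 19
Reactants: 28 (1R,2S,3R)-2-(benzyloxy)-1-[4-(benzyloxy)phenyl]-3-{3,4-bis(benzyloxy)-2-bromo-5-[(4R)-FL]phenyl}-3-[(tert-butyldimethylsilyl)oxy]propan-1-ol
Product: 29 (2R,3S,4R)-3,7,8-tris(benzyloxy)-2-[4-(benzyloxy)phenyl]-4-[(tert-butyldimethylsilyl)oxy]-6-[(4R)-FL]chromane (2,3-cis-3,4-cis)
Conditions: CuI (20 mol%), 3,4,7,8-tetramethyl-1,10-phenanthroline (40 mol%), Cs2CO3 (2 equiv), toluene (0.02 M), 110 °C, argon
Reagents that add atoms: none
Why: Ullmann-type C–O coupling: Cs2CO3 and phenanthroline-bound monovalent copper convert the C2 hydroxyl of 28 into a copper alkoxide, the metal adds oxidatively into the neighbouring C8a–Br bond to give trivalent copper, and reductive elimination forms O1–C8a. The closest known reaction type is the CuI/phenanthroline-catalysed etherification of aryl bromides with secondary alcohols in its intramolecular, chroman-forming version, already used in step 9. Ring C closes in a 6-exo manner at the sp2 carbon C8a. No stereocentre is created: C2, C3 and C4 keep all their bonds, so C2 is retained and the 2,3-syn-3,4-anti chain maps onto the 2,3-cis-3,4-cis ring (C3 is S in 29 only because O4 carries silicon). The step needs chemoselective arylation of O2, which is secured because O3 is a benzyl ether (no five-membered closure) and O4 a silyl ether. It also needs the alkoxide to couple faster than it is dehydrogenated or the silyl group migrates, which the chelating ligand, the intramolecular setting and the exclusion of air should favour. The lower unit and the nine benzyl ethers are inert to carbonate in toluene.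

Step 20
Reactants: 29 (2R,3S,4R)-3,7,8-tris(benzyloxy)-2-[4-(benzyloxy)phenyl]-4-[(tert-butyldimethylsilyl)oxy]-6-[(4R)-FL]chromane
Product: 30 (2R,3R,4R)-3,7,8-tris(benzyloxy)-2-[4-(benzyloxy)phenyl]-6-[(4R)-FL]chroman-4-ol
Conditions: Bu4NF, AcOH (1:1), THF, 0 °C to rt
Reagents that add atoms: none
Why: Fluoride cleavage of the silyl ether under buffered conditions; with all phenols still benzylated the benzylic 4-hydroxyl is not ionised.

Step 21
Reactants: 30 (2R,3R,4R)-3,7,8-tris(benzyloxy)-2-[4-(benzyloxy)phenyl]-6-[(4R)-FL]chroman-4-ol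
Product: 31 (2R,3R,4R)-2-(4-hydroxyphenyl)-6-[(2R,3R,4S)-2-(3,4-dihydroxyphenyl)-3,7,8-trihydroxychroman-4-yl]chromane-3,4,7,8-tetrol
Conditions: H2 (1 atm), Pd(OH)2/C, THF–MeOH 1:1, rt; filtration and evaporation under argon
Reagents that add atoms: none
Why: Hydrogenolysis of the nine benzyl ethers over Pd(OH)2 on carbon in neutral solvent; the decaol should need only filtration and evaporation, and no stereocentre is touched.

Compound list

1 | benzyl propargyl ether [3-(benzyloxy)prop-1-yne] | C#CCOCc1ccccc1 | starting material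
2 | 2-[(E)-3-(benzyloxy)prop-1-en-1-yl]-4,4,5,5-tetramethyl-1,3,2-dioxaborolane | CC1(C)OB(/C=C/COCc2ccccc2)OC1(C)C | intermediate
3 | 2-[(E)-3-(benzyloxy)prop-2-en-1-yl]-4,4,5,5-tetramethyl-1,3,2-dioxaborolane | CC1(C)OB(C/C=C/OCc2ccccc2)OC1(C)C | intermediate
4 | 2-bromoisovanillin (2-bromo-3-hydroxy-4-methoxybenzaldehyde) | O=Cc1ccc(OC)c(O)c1Br | starting material
5 | 2-bromo-3,4-dihydroxybenzaldehyde | O=Cc1ccc(O)c(O)c1Br | intermediate
6 | 3,4-bis(benzyloxy)-2-bromobenzaldehyde | O=Cc1ccc(OCc2ccccc2)c(OCc2ccccc2)c1Br | intermediate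
7 | pinacol borate ester of 8 | C=C[C@H](OCc1ccccc1)[C@H](OB1OC(C)(C)C(C)(C)O1)c1ccc(OCc2ccccc2)c(OCc2ccccc2)c1Br | intermediate (not isolated)
8 | (1R,2S)-2-(benzyloxy)-1-[3,4-bis(benzyloxy)-2-bromophenyl]but-3-en-1-ol | C=C[C@H](OCc1ccccc1)[C@H](O)c1ccc(OCc2ccccc2)c(OCc2ccccc2)c1Br | intermediate
9 | (1R,2S)-2-(benzyloxy)-1-[3,4-bis(benzyloxy)-2-bromophenyl]-1-[(tert-butyldimethylsilyl)oxy]but-3-ene | C=C[C@H](OCc1ccccc1)[C@H](O[Si](C)(C)C(C)(C)C)c1ccc(OCc2ccccc2)c(OCc2ccccc2)c1Br | intermediate
10 | (3S,4R)-3-(benzyloxy)-4-[3,4-bis(benzyloxy)-2-bromophenyl]-4-[(tert-butyldimethylsilyl)oxy]butane-1,2-diol, both epimers at C2 | OCC(O)[C@H](OCc1ccccc1)[C@H](O[Si](C)(C)C(C)(C)C)c1ccc(OCc2ccccc2)c(OCc2ccccc2)c1Br | intermediate (not isolated)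
11 | (2R,3R)-2-(benzyloxy)-3-[3,4-bis(benzyloxy)-2-bromophenyl]-3-[(tert-butyldimethylsilyl)oxy]propanal | O=C[C@H](OCc1ccccc1)[C@H](O[Si](C)(C)C(C)(C)C)c1ccc(OCc2ccccc2)c(OCc2ccccc2)c1Br | intermediate
12 | 1,2-bis(benzyloxy)-4-bromobenzene | Brc1ccc(OCc2ccccc2)c(OCc2ccccc2)c1 | starting material
13 | 3,4-bis(benzyloxy)phenylmagnesium bromide | Br[Mg]c1ccc(OCc2ccccc2)c(OCc2ccccc2)c1 | intermediate (not isolated)
14 | (1R,2S,3R)-2-(benzyloxy)-1-[3,4-bis(benzyloxy)phenyl]-3-[3,4-bis(benzyloxy)-2-bromophenyl]-3-[(tert-butyldimethylsilyl)oxy]propan-1-ol | c1ccccc1COc1ccc([C@@H](O)[C@H](OCc2ccccc2)[C@H](O[Si](C)(C)C(C)(C)C)c2ccc(OCc3ccccc3)c(OCc3ccccc3)c2Br)cc1OCc1ccccc1 | intermediate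
15 | (2R,3S,4R)-3,7,8-tris(benzyloxy)-2-[3,4-bis(benzyloxy)phenyl]-4-[(tert-butyldimethylsilyl)oxy]chromane | c1ccccc1COc1ccc([C@H]2Oc3c(ccc(OCc4ccccc4)c3OCc5ccccc5)[C@@H](O[Si](C)(C)C(C)(C)C)[C@H]2OCc6ccccc6)cc1OCc7ccccc7 | intermediate
16 | (2R,3R,4R)-3,7,8-tris(benzyloxy)-2-[3,4-bis(benzyloxy)phenyl]chroman-4-ol | c1ccccc1COc1ccc([C@H]2Oc3c(ccc(OCc4ccccc4)c3OCc5ccccc5)[C@@H](O)[C@H]2OCc6ccccc6)cc1OCc7ccccc7 | intermediate
17 | 3-bromo-4-(1,3-dithian-2-yl)benzene-1,2-diol | Oc1ccc(C2SCCCS2)c(Br)c1O | intermediate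
18 | 3-bromo-4-(1,3-dithian-2-yl)-6-[(2R,3R,4S)-3,7,8-tris(benzyloxy)-2-[3,4-bis(benzyloxy)phenyl]chroman-4-yl]benzene-1,2-diol | Oc1c(O)c(Br)c(C5SCCCS5)cc1[C@H]2c3ccc(OCc4ccccc4)c(OCc4ccccc4)c3O[C@H](c3ccc(OCc4ccccc4)c(OCc4ccccc4)c3)[C@@H]2OCc2ccccc2 | intermediate
19 | 2-{3,4-bis(benzyloxy)-2-bromo-5-[(2R,3R,4R)-3,7,8-tris(benzyloxy)-2-[3,4-bis(benzyloxy)phenyl]chroman-4-yl]phenyl}-1,3-dithiane | c5ccccc5COc1c(OCc5ccccc5)c(Br)c(C5SCCCS5)cc1[C@H]2c3ccc(OCc4ccccc4)c(OCc4ccccc4)c3O[C@H](c3ccc(OCc4ccccc4)c(OCc4ccccc4)c3)[C@@H]2OCc2ccccc2 | intermediate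
20 | 3,4-bis(benzyloxy)-2-bromo-5-[(2R,3R,4R)-3,7,8-tris(benzyloxy)-2-[3,4-bis(benzyloxy)phenyl]chroman-4-yl]benzaldehyde | O=Cc1cc([C@H]2c3ccc(OCc4ccccc4)c(OCc4ccccc4)c3O[C@H](c3ccc(OCc4ccccc4)c(OCc4ccccc4)c3)[C@@H]2OCc2ccccc2)c(OCc2ccccc2)c(OCc2ccccc2)c1Br | intermediate
21 | pinacol borate ester of 22 | C=C[C@H](OCc5ccccc5)[C@H](OB5OC(C)(C)C(C)(C)O5)c1cc([C@H]2c3ccc(OCc4ccccc4)c(OCc4ccccc4)c3O[C@H](c3ccc(OCc4ccccc4)c(OCc4ccccc4)c3)[C@@H]2OCc2ccccc2)c(OCc2ccccc2)c(OCc2ccccc2)c1Br | intermediate (not isolated)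
22 | (1R,2S)-2-(benzyloxy)-1-{3,4-bis(benzyloxy)-2-bromo-5-[(4R)-FL]phenyl}but-3-en-1-ol | C=C[C@H](OCc5ccccc5)[C@H](O)c1cc([C@H]2c3ccc(OCc4ccccc4)c(OCc4ccccc4)c3O[C@H](c3ccc(OCc4ccccc4)c(OCc4ccccc4)c3)[C@@H]2OCc2ccccc2)c(OCc2ccccc2)c(OCc2ccccc2)c1Br | intermediate
23 | (1R,2S)-2-(benzyloxy)-1-{3,4-bis(benzyloxy)-2-bromo-5-[(4R)-FL]phenyl}-1-[(tert-butyldimethylsilyl)oxy]but-3-ene | C=C[C@H](OCc5ccccc5)[C@H](O[Si](C)(C)C(C)(C)C)c1cc([C@H]2c3ccc(OCc4ccccc4)c(OCc4ccccc4)c3O[C@H](c3ccc(OCc4ccccc4)c(OCc4ccccc4)c3)[C@@H]2OCc2ccccc2)c(OCc2ccccc2)c(OCc2ccccc2)c1Br | intermediate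
24 | (3S,4R)-3-(benzyloxy)-4-{3,4-bis(benzyloxy)-2-bromo-5-[(4R)-FL]phenyl}-4-[(tert-butyldimethylsilyl)oxy]butane-1,2-diol, both epimers at C2 | OCC(O)[C@H](OCc5ccccc5)[C@H](O[Si](C)(C)C(C)(C)C)c1cc([C@H]2c3ccc(OCc4ccccc4)c(OCc4ccccc4)c3O[C@H](c3ccc(OCc4ccccc4)c(OCc4ccccc4)c3)[C@@H]2OCc2ccccc2)c(OCc2ccccc2)c(OCc2ccccc2)c1Br | intermediate (not isolated)
25 | (2R,3R)-2-(benzyloxy)-3-{3,4-bis(benzyloxy)-2-bromo-5-[(4R)-FL]phenyl}-3-[(tert-butyldimethylsilyl)oxy]propanal | O=C[C@H](OCc5ccccc5)[C@H](O[Si](C)(C)C(C)(C)C)c1cc([C@H]2c3ccc(OCc4ccccc4)c(OCc4ccccc4)c3O[C@H](c3ccc(OCc4ccccc4)c(OCc4ccccc4)c3)[C@@H]2OCc2ccccc2)c(OCc2ccccc2)c(OCc2ccccc2)c1Br | intermediate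
26 | 1-(benzyloxy)-4-bromobenzene | Brc1ccc(OCc2ccccc2)cc1 | starting material
27 | 4-(benzyloxy)phenylmagnesium bromide | Br[Mg]c1ccc(OCc2ccccc2)cc1 | intermediate (not isolated)
28 | (1R,2S,3R)-2-(benzyloxy)-1-[4-(benzyloxy)phenyl]-3-{3,4-bis(benzyloxy)-2-bromo-5-[(4R)-FL]phenyl}-3-[(tert-butyldimethylsilyl)oxy]propan-1-ol (C1, C2, C3 = flavan C2, C3, C4) | c6ccccc6COc1ccc([C@@H](O)[C@H](OCc6ccccc6)[C@H](O[Si](C)(C)C(C)(C)C)c3cc([C@H]4c5ccc(OCc6ccccc6)c(OCc6ccccc6)c5O[C@H](c5ccc(OCc6ccccc6)c(OCc6ccccc6)c5)[C@@H]4OCc6ccccc6)c(OCc6ccccc6)c(OCc6ccccc6)c3Br)cc1 | intermediate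
29 | (2R,3S,4R)-3,7,8-tris(benzyloxy)-2-[4-(benzyloxy)phenyl]-4-[(tert-butyldimethylsilyl)oxy]-6-[(4R)-FL]chromane | c6ccccc6COc1ccc([C@H]2Oc3c(cc([C@H]4c5ccc(OCc6ccccc6)c(OCc6ccccc6)c5O[C@H](c5ccc(OCc6ccccc6)c(OCc6ccccc6)c5)[C@@H]4OCc6ccccc6)c(OCc6ccccc6)c3OCc6ccccc6)[C@@H](O[Si](C)(C)C(C)(C)C)[C@H]2OCc6ccccc6)cc1 | intermediate
30 | (2R,3R,4R)-3,7,8-tris(benzyloxy)-2-[4-(benzyloxy)phenyl]-6-[(4R)-FL]chroman-4-ol | c6ccccc6COc1ccc([C@H]2Oc3c(cc([C@H]4c5ccc(OCc6ccccc6)c(OCc6ccccc6)c5O[C@H](c5ccc(OCc6ccccc6)c(OCc6ccccc6)c5)[C@@H]4OCc6ccccc6)c(OCc6ccccc6)c3OCc6ccccc6)[C@@H](O)[C@H]2OCc6ccccc6)cc1 | intermediate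
31 | (2R,3R,4R)-2-(4-hydroxyphenyl)-6-[(2R,3R,4S)-2-(3,4-dihydroxyphenyl)-3,7,8-trihydroxychroman-4-yl]chromane-3,4,7,8-tetrol | Oc1ccc([C@H]2Oc3c(cc([C@H]4c5ccc(O)c(O)c5O[C@H](c5ccc(O)c(O)c5)[C@@H]4O)c(O)c3O)[C@@H](O)[C@H]2O)cc1 | target

Total step count: 21. Longest linear sequence: 18 steps (steps 3 to 10 and 12 to 21 from 4; the same length through steps 1, 2, 5 to 10 and 12 to 21 from 1).

Steps least certain to work

Step 19 (key step, rehearsed in step 9). Oxidative addition into the electron-rich C8a–Br bond, which has substituents on both ortho positions, may be slow. Side processes could then take over: migration of the silyl group from O4 to the C2 alkoxide, copper-mediated dehydrogenation of the benzylic alkoxide, or loss of bromine by protonation. Fallback: 28 is first converted by a base-free aromatic Finkelstein exchange (CuI, NaI, trans-N,N'-dimethylcyclohexane-1,2-diamine, 1,4-dioxane, 110 °C; the free hydroxyl is untouched) into the aryl iodide F1. F1 adds to copper far more readily and should cyclise with the same CuI/phenanthroline/Cs2CO3 system at 60 to 80 °C, which brings the route back to 29.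

Step 12. Ring A may be alkylated at the wrong position (C5, para to O8) or on oxygen, and the cation may condense with the benzyloxy-substituted rings of a second molecule of 16. Either would lower the amount of the C6-linked 3',4'-trans product. Fallback: regiocontrol is moved from a catechol to a single phenol. Starting from 5, the dianion (NaH, 2.2 equiv, DMSO) is benzylated with one equivalent of BnBr at the more nucleophilic O3 to give 3-(benzyloxy)-2-bromo-4-hydroxybenzaldehyde F2. Dithioacetalisation as in step 11 gives 2-(benzyloxy)-3-bromo-4-(1,3-dithian-2-yl)phenol F3, in which only the hydroxyl para to the masked formyl group activates the ring. Coupling with 16 as in step 12 gives the mono-phenol F4, and benzylation of its one hydroxyl (BnBr, K2CO3, DMF) returns the route to 19.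

Steps 5 and 15. Face selection on the ortho-brominated aldehydes may be incomplete, and partial E to Z isomerisation of 3 would bring in the syn diastereomer. Fallback (written for step 5; the same sequence applies from 20 to 25): an auxiliary-controlled anti-glycolate aldol replaces the allylboration. The chlorotitanium enolate of (S)-4-benzyl-3-(benzyloxyacetyl)-1,3-oxazolidine-2-thione (TiCl4, iPr2NEt, CH2Cl2, −78 °C) is added to 6 precomplexed with TiCl4. The open transition state should give the anti adduct F5. Silylation (TBSOTf, 2,6-lutidine) gives F6, and iBu2AlH at −78 °C reduces the imide directly to aldehyde 11. The fallback sets out from 6 and returns at 11, bypassing 8 and 9.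

Steps 8 and 18. Chelation control may be incomplete, which would put the C2 epimer (leading to a 2,3-trans flavan) into the product, and the α-alkoxy aldehyde may enolise under the basic Grignard reagent. Fallback (written for step 18): the C2 stereocentre is set by reduction instead of addition. The mixture of 28 and its C2 epimer is oxidised with Dess–Martin periodinane (NaHCO3, CH2Cl2) to the aryl ketone F7. Corey–Bakshi–Shibata reduction with (R)-2-methyl-CBS-oxazaborolidine and BH3·SMe2, whose reagent preference coincides with the Felkin–Anh preference of the α-benzyloxy ketone, should return 28 as the 2,3-syn alcohol.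

Step 21. During hydrogenolysis the benzylic C4–O bond may be cleaved as well, and the free decaol may ionise at C4 or oxidise in air during handling. Fallback: the order of the last two steps is reversed. 29 is hydrogenolysed first (H2, Pd(OH)2/C, THF–MeOH), so that the silyl ether shields the C4–O bond, giving the 4-O-silyl decaol precursor F8. The silyl group is then removed with Bu4NF/AcOH in THF under argon to give 31.

Further compounds

F1 | step 19 | (1R,2S,3R)-2-(benzyloxy)-1-[4-(benzyloxy)phenyl]-3-{3,4-bis(benzyloxy)-2-iodo-5-[(4R)-FL]phenyl}-3-[(tert-butyldimethylsilyl)oxy]propan-1-ol | c6ccccc6COc1ccc([C@@H](O)[C@H](OCc6ccccc6)[C@H](O[Si](C)(C)C(C)(C)C)c3cc([C@H]4c5ccc(OCc6ccccc6)c(OCc6ccccc6)c5O[C@H](c5ccc(OCc6ccccc6)c(OCc6ccccc6)c5)[C@@H]4OCc6ccccc6)c(OCc6ccccc6)c(OCc6ccccc6)c3I)cc1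
F2 | step 12 | 3-(benzyloxy)-2-bromo-4-hydroxybenzaldehyde | O=Cc1ccc(O)c(OCc2ccccc2)c1Br
F3 | step 12 | 2-(benzyloxy)-3-bromo-4-(1,3-dithian-2-yl)phenol | Oc1ccc(C2SCCCS2)c(Br)c1OCc1ccccc1
F4 | step 12 | 2-(benzyloxy)-3-bromo-4-(1,3-dithian-2-yl)-6-[(2R,3R,4S)-3,7,8-tris(benzyloxy)-2-[3,4-bis(benzyloxy)phenyl]chroman-4-yl]phenol | Oc1c(OCc5ccccc5)c(Br)c(C5SCCCS5)cc1[C@H]2c3ccc(OCc4ccccc4)c(OCc4ccccc4)c3O[C@H](c3ccc(OCc4ccccc4)c(OCc4ccccc4)c3)[C@@H]2OCc2ccccc2
F5 | step 5 | (S)-4-benzyl-3-[(2R,3R)-2-(benzyloxy)-3-[3,4-bis(benzyloxy)-2-bromophenyl]-3-hydroxypropanoyl]-1,3-oxazolidine-2-thione | S=C1OC[C@H](Cc2ccccc2)N1C(=O)[C@H](OCc2ccccc2)[C@H](O)c2ccc(OCc3ccccc3)c(OCc3ccccc3)c2Br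
F6 | step 5 | (S)-4-benzyl-3-[(2R,3R)-2-(benzyloxy)-3-[3,4-bis(benzyloxy)-2-bromophenyl]-3-[(tert-butyldimethylsilyl)oxy]propanoyl]-1,3-oxazolidine-2-thione | S=C1OC[C@H](Cc2ccccc2)N1C(=O)[C@H](OCc2ccccc2)[C@H](O[Si](C)(C)C(C)(C)C)c2ccc(OCc3ccccc3)c(OCc3ccccc3)c2Br
F7 | step 18 | (2R,3R)-2-(benzyloxy)-1-[4-(benzyloxy)phenyl]-3-{3,4-bis(benzyloxy)-2-bromo-5-[(4R)-FL]phenyl}-3-[(tert-butyldimethylsilyl)oxy]propan-1-one | c6ccccc6COc1ccc(C(=O)[C@H](OCc6ccccc6)[C@H](O[Si](C)(C)C(C)(C)C)c3cc([C@H]4c5ccc(OCc6ccccc6)c(OCc6ccccc6)c5O[C@H](c5ccc(OCc6ccccc6)c(OCc6ccccc6)c5)[C@@H]4OCc6ccccc6)c(OCc6ccccc6)c(OCc6ccccc6)c3Br)cc1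
F8 | step 21 | 4-O-(tert-butyldimethylsilyl) ether of 31 | Oc1ccc([C@H]2Oc3c(cc([C@H]4c5ccc(O)c(O)c5O[C@H](c5ccc(O)c(O)c5)[C@@H]4O)c(O)c3O)[C@@H](O[Si](C)(C)C(C)(C)C)[C@H]2O)cc1
A1 | alternative 1 | hepta-O-benzyl 4-O-silyl derivative of 31 with O3 and O3' free | c6ccccc6COc1ccc([C@H]2Oc3c(cc([C@H]4c5ccc(OCc6ccccc6)c(OCc6ccccc6)c5O[C@H](c5ccc(OCc6ccccc6)c(OCc6ccccc6)c5)[C@@H]4O)c(OCc6ccccc6)c3OCc6ccccc6)[C@@H](O[Si](C)(C)C(C)(C)C)[C@H]2O)cc1
A2 | alternative 1 | open-chain bis(cis-epoxide) with free phenols at C8a and C8a' | c6ccccc6COc1ccc([C@@H]7O[C@@H]7[C@H](O[Si](C)(C)C(C)(C)C)c3cc([C@@H](c5ccc(OCc6ccccc6)c(OCc6ccccc6)c5O)[C@H]8O[C@H]8c5ccc(OCc6ccccc6)c(OCc6ccccc6)c5)c(OCc6ccccc6)c(OCc6ccccc6)c3O)cc1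
A3 | alternative 2 | 2',3'-cis-3',4'-trans 4'-aryl flavan-3'-ol with a 2-hydroxy-3,4-bis(benzyloxy)phenyl group at C4' | Oc3c(OCc6ccccc6)c(OCc6ccccc6)ccc3[C@H]4c5ccc(OCc6ccccc6)c(OCc6ccccc6)c5O[C@H](c5ccc(OCc6ccccc6)c(OCc6ccccc6)c5)[C@@H]4O
A4 | alternative 2 | cis-epoxide carrying two 2-hydroxy-3,4-bis(benzyloxy)phenyl groups at C4' | Oc1c(OCc6ccccc6)c(OCc6ccccc6)ccc1C(c1ccc(OCc6ccccc6)c(OCc6ccccc6)c1O)[C@H]2O[C@H]2c1ccc(OCc6ccccc6)c(OCc6ccccc6)c1
A5 | alternative 3 | hepta-O-benzyl derivative of 31 as its 3,4-cyclic carbonate with O7 free | c6ccccc6COc1ccc([C@H]2Oc3c(cc([C@H]4c5ccc(OCc6ccccc6)c(OCc6ccccc6)c5O[C@H](c5ccc(OCc6ccccc6)c(OCc6ccccc6)c5)[C@@H]4OCc6ccccc6)c(O)c3OCc6ccccc6)[C@@H](OC(=O)O7)[C@H]27)cc1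
A6 | alternative 3 | (2S,3R)-2-(benzyloxy)-3-[2,3-bis(benzyloxy)phenoxy]-3-[3,4-bis(benzyloxy)phenyl]propanal | O=C[C@@H](OCc6ccccc6)[C@H](Oc1cccc(OCc6ccccc6)c1OCc6ccccc6)c1ccc(OCc6ccccc6)c(OCc6ccccc6)c1
A7 | alternative 3 | 3,4-cyclic carbonate of (2R,3R,4R)-8-(benzyloxy)-2-[4-(benzyloxy)phenyl]chromane-3,4,7-triol | c6ccccc6COc1ccc([C@H]2Oc3c(ccc(O)c3OCc6ccccc6)[C@@H](OC(=O)O7)[C@H]27)cc1
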